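1. The easy step: the gas stands held at 0.73 mM in dawn, midnight, noon and winter, as in violet and green, so it is frozen out of the comparison, leaving time, temperature and charge.

| flask | solid substrate | gas | temperature | remark | time |
|---|---|---|---|---|---|
| violet | 5.8 mM | 0.73 mM (held) | 0 °C | run made earlier |  |
| green | 73 mM | 0.73 mM (held) | 44 °C | run made earlier |  |
| dawn | 4.0 mM | 0.73 mM (held) | −20 °C |  | 8.0 h |
| midnight | 25 mM | 0.73 mM (held) | 60 °C |  | 8.0 h |
| noon | 16 mM | 0.73 mM (held) | 20 °C |  | 8.0 h |
| winter | 60 mM | 0.73 mM (held) | 35 °C |  | 8.0 h |

violet run (percent of the solid substrate charged)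

| time / h | target / % |
|---|---|
| 2.50 | 0 |
| 4.00 | 0 |
| 6.00 | 2.9 |
| 8.00 | 3.0 |
| 10.0 | 4.5 |
| 15.0 | 9.0 |

green run (percent of the solid substrate charged)

| time / min | target / % |
|---|---|
| 8.00 | 1.4 |
| 12.0 | 0 |
| 20.0 | 1.4 |
| 30.0 | 0 |
| 50.0 | 0.6 |
| 80.0 | 3.3 |
| 120 | 1.3 |

(each reading ± 1 percentage point)

1. the flasks by amount of target, in percent of the solid substrate charged, highest first, at 8.0 h (dawn / midnight / noon / winter)
2. the amount of target, in percent of the solid substrate charged of the flask you put first, at 8.0 h
3. the amount of target, in percent of the solid substrate charged of the flask you put last, at 8.0 h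

- solid, in amounts per volume of the solution: solid substrate
- at the start none of the solid substrate is in solution
- at the start none of the gas is in solution
- what has only dissolved of solid substrate counts as not reacted

2. Violet's target appears after a lag and then climbs roughly with the square of time, as for target formed through a hidden stage. Violet's last reading gives 50.0 h for the square-law time τ, the time at which growth with the square of time would reach the whole charge. The fraction of target is then (t/τ) squared. Read at two times in one flask, τ stays level while the square law holds, and a lengthening τ marks its end.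

3. Any relative error in τ doubles in the yield, so each input is weighed in turn. Violet's 9.0% carries a scatter of 1 percentage point, which is tolerable. Green's 1.3% is smaller under that same scatter, so the temperature trend is the weak number. Charge changes together with temperature between the runs (5.8 mM against 73 mM), so this reckoning sets its effect aside.

4. Green's last reading gives τ = 17.5 h, with that reading's scatter. My own reckoning takes ln τ as straight in temperature and gives midnight 44.6%, winter 13.6%, noon 6.63% and dawn 0.988%.

5. The forecast gives the same order, midnight > winter > noon > dawn, with different numbers: top 60% (30% to 90%) and low 0.5% (0% to 2%). It adds that “the order probably holds”.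

6. The flasks give noon > winter > midnight > dawn, with top 21.1% and low 0.0576%.

    reagent + intermediate A ⇌ intermediate B (K = 880 M⁻¹, k = 369 M⁻¹ h⁻¹, Ea = 37.0 kJ mol⁻¹, ΔH = −42.0 kJ mol⁻¹)
    starting material + reagent → intermediate C (k = 430 M⁻¹ h⁻¹, Ea = 46.0 kJ mol⁻¹)
    intermediate C → target (k = 0.584 h⁻¹, Ea = 94.0 kJ mol⁻¹)
    starting material → intermediate A (k = 0.486 h⁻¹, Ea = 96.0 kJ mol⁻¹)
    solid substrate ⇌ starting material, rate k5*(cs5 - [starting material]) while solid is left; crystals form when [starting material] > cs5 (solubility = 8.50 mM, k = 2.54 h⁻¹)
    intermediate C ⇌ intermediate D (K = 0.790, k = 0.469 h⁻¹, Ea = 87.0 kJ mol⁻¹, ΔH = 20.0 kJ mol⁻¹)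
    reagent + intermediate C ⇌ intermediate E (K = 4160 M⁻¹, k = 681 M⁻¹ h⁻¹, Ea = 47.0 kJ mol⁻¹, ΔH = −72.0 kJ mol⁻¹)
    gas ⇌ reagent, rate k8*(csat - [reagent]) (kL = 13.7 h⁻¹)
    (constants at 20 °C)

7. In noon, starting material fell from 11.4% at 4.00 h to 0.505% at 8.00 h while target rose from 12.9% to 21.1%, and τ lengthened from 11.1 h to 17.4 h, beside the 50.0 h read from violet at its own temperature and charge. In midnight, starting material already stood at 0% at 4.00 h, with intermediate A at 88.8%; target stayed at 4.03% up to 8.00 h, and τ became twice its value at 4.00 h. Dawn, with starting material still at 87.6% at 8.00 h, gave τ = 330 h at 4.00 h and 333 h at 8.00 h.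

The readings are simulated with constants of no real substance; the scatter is artificial.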